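The dihydrochalcone is disconnected between the ketone carbon and its α-methylene. That bond is made in one atom-economic operation: a rhodium-catalysed anti-Markovnikov hydroacylation in which the formyl C–H of unprotected 2,4,6-trihydroxy-3-prenylbenzaldehyde adds across the vinyl group of a MOM-protected 3,4-dioxygenated 5-prenylstyrene. The step exploits the phenolic oxygens on C2' and C6' of the phloroglucinol ring, flanking the acyl-bearing C1': as a salicylaldehyde-type chelate they guide rhodium into the formyl C–H bond and suppress decarbonylation. The aldehyde arises by one C-prenylation; the styrene from 3-bromo-4,5-dihydroxybenzaldehyde by MOM protection, Stille prenylation and Wittig methylenation. Acidic MOM cleavage finishes the route.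

Key step: step 5

Remark: the target has no stereocentre and no configurational double bond (each prenyl alkene carries two identical methyl groups), so the main route needs no stereodescriptors. Compounds 1 and 3 and the reagents prenyl bromide, MOMCl, tributyl(prenyl)stannane and methyltriphenylphosphonium bromide are taken as commercial.

Step 1
Reactants: 1 2,4,6-trihydroxybenzaldehyde
Product: 2 2,4,6-trihydroxy-3-(3-methylbut-2-en-1-yl)benzaldehyde
Conditions: prenyl bromide (0.9 equiv), DBU (1.0 equiv), THF, 0 °C → rt
Reagents that add atoms: prenyl bromide (1-bromo-3-methylbut-2-ene), CC(C)=CCBr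
Why: Direct C-prenylation (C-alkylation of an ambident phloroglucinol phenoxide): the amidine base forms a tight mono-phenoxide that attacks the primary carbon of the soft allylic bromide through ring carbon C3, and since C3 and C5 of 1 are equivalent only one mono-C-prenyl isomer can form, a slight excess of 1 limiting a second alkylation.

Step 2
Reactants: 3 3-bromo-4,5-dihydroxybenzaldehyde
Product: 4 3-bromo-4,5-bis(methoxymethoxy)benzaldehyde
Conditions: MOMCl (3 equiv), i-Pr2NEt (4 equiv), CH2Cl2, 0 °C → rt
Reagents that add atoms: chloromethyl methyl ether (MOMCl), COCCl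
Why: MOM protection (O-alkylation of both catechol hydroxyls by the oxocarbenium-type chloride under Hünig's base) leaves the aldehyde and aryl bromide untouched and gives ethers that withstand the palladium, ylide and rhodium steps that follow.

Step 3
Reactants: 4 3-bromo-4,5-bis(methoxymethoxy)benzaldehyde
Product: 5 3,4-bis(methoxymethoxy)-5-(3-methylbut-2-en-1-yl)benzaldehyde
Conditions: tributyl(prenyl)stannane (1.3 equiv), Pd(PPh3)4 (5 mol%), DMF, 90 °C
Reagents that add atoms: tributyl(3-methylbut-2-en-1-yl)stannane, CCCC[Sn](CCCC)(CCCC)CC=C(C)C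
Why: Stille cross-coupling: oxidative addition of Pd(0) into the Ar–Br bond, transmetalation with the allylic stannane and reductive elimination at the less hindered primary terminus of the prenyl ligand should give the linear 3-methylbut-2-enyl arene, with the aldehyde and MOM ethers inert.

Step 4
Reactants: 5 3,4-bis(methoxymethoxy)-5-(3-methylbut-2-en-1-yl)benzaldehyde
Product: 6 5-ethenyl-1,2-bis(methoxymethoxy)-3-(3-methylbut-2-en-1-yl)benzene
Conditions: Ph3PCH3Br (1.3 equiv), KOt-Bu (1.3 equiv), THF, 0 °C → rt
Reagents that add atoms: methyltriphenylphosphonium bromide, C[P+](c1ccccc1)(c1ccccc1)c1ccccc1.[Br-]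
Why: Wittig olefination with the non-stabilised methylene ylide converts the aryl aldehyde into the vinyl group, and the MOM ethers and the trisubstituted prenyl alkene are inert to the ylide.

Step 5
Reactants: 2 2,4,6-trihydroxy-3-(3-methylbut-2-en-1-yl)benzaldehyde; 6 5-ethenyl-1,2-bis(methoxymethoxy)-3-(3-methylbut-2-en-1-yl)benzene (1.5 equiv)
Product: 7 3-[3,4-bis(methoxymethoxy)-5-(3-methylbut-2-en-1-yl)phenyl]-1-[2,4,6-trihydroxy-3-(3-methylbut-2-en-1-yl)phenyl]propan-1-one
Conditions: [Rh(cod)OMe]2 (2.5 mol%), bulky BINOL-derived phosphoramidite (10 mol%), K3PO4 (10 mol%), THF, 70 °C, Ar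
Reagents that add atoms: none
Why: Rh-catalysed chelation-assisted intermolecular alkene hydroacylation, the known coupling of salicylaldehydes with terminal alkenes: the basic Rh(I) species turns the C2'–OH (or the equivalent ortho C6'–OH) of 2 into a κ2-O,O rhodium salicylaldehydate, oxidative addition of the formyl C–H bond gives a five-membered acyl–Rh(III)–hydride chelate, the vinyl group of 6 inserts reversibly into Rh–H, and C–C reductive elimination from the primary alkyl–acyl complex forms the ketone C(=O)–CH2 bond before protonolysis by the next molecule of 2 releases 7. No ring is closed and no stereocentre is formed, and every atom of 2 and 6 ends in 7. The step needs linear (anti-Markovnikov) regioselectivity against the benzylic rhodium alkyl that vinylarenes favour: the bulky monodentate phosphoramidite should slow reductive elimination from the secondary benzylic alkyl so that the reversible insertion drains through the primary one, and because both ring-B oxygens are capped as MOM ethers and lie meta and para to the vinyl group, no phenoxide can direct rhodium to the benzylic carbon. It also needs chemoselectivity for the monosubstituted vinyl group over the two trisubstituted prenyl alkenes, which are too hindered to insert, and freedom from decarbonylation, which the rigid phenoxide chelate prevents. The non-chelating C4'–OH of 2 should be tolerated because the cycle itself runs on a phenol/phenoxide shuttle and only catalytic base is present, so the aldehyde is not tied up as a polyphenoxide.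

Step 6
Reactants: 7 3-[3,4-bis(methoxymethoxy)-5-(3-methylbut-2-en-1-yl)phenyl]-1-[2,4,6-trihydroxy-3-(3-methylbut-2-en-1-yl)phenyl]propan-1-one
Product: 8 2',4',6',3,4-pentahydroxy-3',5-diprenyldihydrochalcone (3-[3,4-dihydroxy-5-(3-methylbut-2-en-1-yl)phenyl]-1-[2,4,6-trihydroxy-3-(3-methylbut-2-en-1-yl)phenyl]propan-1-one)
Conditions: 3 M aq. HCl (cat.), degassed MeOH, rt → 40 °C
Reagents that add atoms: none
Why: Acid-catalysed acetal exchange (MOM cleavage) in methanol frees the two catechol hydroxyls as dimethoxymethane, and dilute acid near room temperature is the standard way to unmask prenylated polyphenols without closing the ortho-prenyl phenols to 2,2-dimethylchromans.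

Compound list
1 | 2,4,6-trihydroxybenzaldehyde | O=Cc1c(O)cc(O)cc1O | starting material
2 | 2,4,6-trihydroxy-3-(3-methylbut-2-en-1-yl)benzaldehyde | O=Cc1c(O)cc(O)c(CC=C(C)C)c1O | intermediate
3 | 3-bromo-4,5-dihydroxybenzaldehyde | O=Cc1cc(O)c(O)c(Br)c1 | starting material
4 | 3-bromo-4,5-bis(methoxymethoxy)benzaldehyde | O=Cc1cc(OCOC)c(OCOC)c(Br)c1 | intermediate
5 | 3,4-bis(methoxymethoxy)-5-(3-methylbut-2-en-1-yl)benzaldehyde | O=Cc1cc(OCOC)c(OCOC)c(CC=C(C)C)c1 | intermediate
6 | 5-ethenyl-1,2-bis(methoxymethoxy)-3-(3-methylbut-2-en-1-yl)benzene | C=Cc1cc(OCOC)c(OCOC)c(CC=C(C)C)c1 | intermediate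
7 | 3-[3,4-bis(methoxymethoxy)-5-(3-methylbut-2-en-1-yl)phenyl]-1-[2,4,6-trihydroxy-3-(3-methylbut-2-en-1-yl)phenyl]propan-1-one | CC(C)=CCc1cc(CCC(=O)c2c(O)cc(O)c(CC=C(C)C)c2O)cc(OCOC)c1OCOC | intermediate
8 | 2',4',6',3,4-pentahydroxy-3',5-diprenyldihydrochalcone | CC(C)=CCc1cc(CCC(=O)c2c(O)cc(O)c(CC=C(C)C)c2O)cc(O)c1O | target

Total step count: 6. Longest linear sequence: 5 steps (3 → 4 → 5 → 6 → 7 → 8).

Steps most likely to fail

Step 5 (key step). The hydride insertion may place rhodium on the benzylic carbon and lead to branched acylation, or turnover may stall through binding of rhodium by the polyphenol. The fallback sets out from 6 and 2 and comes back at 8, forming the same carbon–carbon bond by 1,2-addition. Anti-Markovnikov hydroboration of the vinyl group of 6 with 9-BBN (THF, 0 °C → rt; the trisubstituted prenyl alkene reacts much more slowly) and NaOH/H2O2 oxidation would give 2-[3,4-bis(methoxymethoxy)-5-(3-methylbut-2-en-1-yl)phenyl]ethan-1-ol F1. Iodination (I2, PPh3, imidazole, CH2Cl2) would give 5-(2-iodoethyl)-1,2-bis(methoxymethoxy)-3-(3-methylbut-2-en-1-yl)benzene F2. In parallel, 2 would be fully protected (MOMCl, NaH, DMF) as 2,4,6-tris(methoxymethoxy)-3-(3-methylbut-2-en-1-yl)benzaldehyde F3. Iodine–lithium exchange on F2 (t-BuLi, 2 equiv, Et2O, −78 °C) would give {2-[3,4-bis(methoxymethoxy)-5-(3-methylbut-2-en-1-yl)phenyl]ethyl}lithium F4 (not isolated). Its addition to F3 would give racemic 3-[3,4-bis(methoxymethoxy)-5-(3-methylbut-2-en-1-yl)phenyl]-1-[2,4,6-tris(methoxymethoxy)-3-(3-methylbut-2-en-1-yl)phenyl]propan-1-ol F5. Dess–Martin oxidation would give 3-[3,4-bis(methoxymethoxy)-5-(3-methylbut-2-en-1-yl)phenyl]-1-[2,4,6-tris(methoxymethoxy)-3-(3-methylbut-2-en-1-yl)phenyl]propan-1-one F6, and HCl/MeOH would remove all five MOM groups to give 8.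

Step 1. O-alkylation, a second C-alkylation at C5 and geminal dialkylation with loss of aromaticity may compete with the single C-prenylation. The fallback sets out from 1 and comes back at 2. Selective protection of the two hydroxyls that are easiest to reach (MOMCl 2.2 equiv, i-Pr2NEt, CH2Cl2, 0 °C; one hydrogen-bonded ortho hydroxyl stays free) would give 2-hydroxy-4,6-bis(methoxymethoxy)benzaldehyde F7. O-Prenylation (prenyl bromide, K2CO3, acetone) would give 2,4-bis(methoxymethoxy)-6-[(3-methylbut-2-en-1-yl)oxy]benzaldehyde F8. Heating in N,N-diethylaniline (about 200 °C) should bring about the tandem aromatic Claisen/Cope shift that moves the prenyl group to the ring carbon para to the ether oxygen, giving 6-hydroxy-2,4-bis(methoxymethoxy)-3-(3-methylbut-2-en-1-yl)benzaldehyde F9. Mild HCl/MeOH would then give 2.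

Step 3. Allylic transposition on palladium may lead to bond formation at the tertiary terminus (reverse prenylation), and oxidative addition next to the ortho MOM ether may be slow. The fallback sets out from 4 and comes back at 5. Stille coupling of 4 with allyltributylstannane (Pd(PPh3)4, DMF, 90 °C), which has no regiochemical ambiguity, would give 3,4-bis(methoxymethoxy)-5-(prop-2-en-1-yl)benzaldehyde F10. Olefin cross-metathesis with excess 2-methylbut-2-ene (Grubbs second-generation catalyst, CH2Cl2, 40 °C) would convert the allyl group into the prenyl group of 5.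

Further compounds
F1 | step 5 | 2-[3,4-bis(methoxymethoxy)-5-(3-methylbut-2-en-1-yl)phenyl]ethan-1-ol | OCCc1cc(OCOC)c(OCOC)c(CC=C(C)C)c1
F2 | step 5 | 5-(2-iodoethyl)-1,2-bis(methoxymethoxy)-3-(3-methylbut-2-en-1-yl)benzene | ICCc1cc(OCOC)c(OCOC)c(CC=C(C)C)c1
F3 | step 5 | 2,4,6-tris(methoxymethoxy)-3-(3-methylbut-2-en-1-yl)benzaldehyde | O=Cc1c(OCOC)cc(OCOC)c(CC=C(C)C)c1OCOC
F4 | step 5 | {2-[3,4-bis(methoxymethoxy)-5-(3-methylbut-2-en-1-yl)phenyl]ethyl}lithium | [Li]CCc1cc(OCOC)c(OCOC)c(CC=C(C)C)c1
F5 | step 5 | racemic 3-[3,4-bis(methoxymethoxy)-5-(3-methylbut-2-en-1-yl)phenyl]-1-[2,4,6-tris(methoxymethoxy)-3-(3-methylbut-2-en-1-yl)phenyl]propan-1-ol | CC(C)=CCc1cc(CCC(O)c2c(OCOC)cc(OCOC)c(CC=C(C)C)c2OCOC)cc(OCOC)c1OCOC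
F6 | step 5 | 3-[3,4-bis(methoxymethoxy)-5-(3-methylbut-2-en-1-yl)phenyl]-1-[2,4,6-tris(methoxymethoxy)-3-(3-methylbut-2-en-1-yl)phenyl]propan-1-one | CC(C)=CCc1cc(CCC(=O)c2c(OCOC)cc(OCOC)c(CC=C(C)C)c2OCOC)cc(OCOC)c1OCOC
F7 | step 1 | 2-hydroxy-4,6-bis(methoxymethoxy)benzaldehyde | O=Cc1c(O)cc(OCOC)cc1OCOC
F8 | step 1 | 2,4-bis(methoxymethoxy)-6-[(3-methylbut-2-en-1-yl)oxy]benzaldehyde | O=Cc1c(OCC=C(C)C)cc(OCOC)cc1OCOC
F9 | step 1 | 6-hydroxy-2,4-bis(methoxymethoxy)-3-(3-methylbut-2-en-1-yl)benzaldehyde | O=Cc1c(O)cc(OCOC)c(CC=C(C)C)c1OCOC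
F10 | step 3 | 3,4-bis(methoxymethoxy)-5-(prop-2-en-1-yl)benzaldehyde | O=Cc1cc(OCOC)c(OCOC)c(CC=C)c1
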